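The disconnection cuts the oxepine ring away from the benzene edge C5a–C9a: the aryl–C5 and aryl–O1 bonds are made together by a one-pot Suzuki–Miyaura coupling/intramolecular SNAr annulation. The step exploits the ortho placement of C5 and O1 on the benzo ring and the para relationship between C9a and the C7 side-chain carbon. Kept as an aldehyde, that carbon activates a C9a–F bond, while a C5a–Br bond is the only cross-coupling site. The precursors are 3-bromo-4-fluorobenzaldehyde and a (Z)-dienylboronate alcohol that carries O1, C2–C5 and the exocyclic methylene, built from 2-bromoallyl alcohol. Aldehyde reduction and stearoylation then complete the target.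

Key step: step 4

Remarks: 1-benzoxepine numbering is used (O1, C2, C3, C4, C5, C5a, C6 to C9, C9a). The acyl group is read as octadecanoyl (stearoyl). The target has no stereocentre; its only stereo-element is the ring-enforced cis C4=C5 alkene.

Step 1
Reactants: 1 2-bromoprop-2-en-1-ol; 2 ethynyltrimethylsilane
Product: 3 2-methylidene-4-(trimethylsilyl)but-3-yn-1-ol
Conditions: Pd(PPh3)2Cl2 (2 mol%), CuI (4 mol%), Et3N, THF, rt to 40 °C
Reagents that add atoms: none
Why: Sonogashira coupling (oxidative addition of zerovalent palladium into the vinylic C–Br bond, transmetalation from the copper acetylide, reductive elimination) should give the silyl-capped 1,3-enyne, and the free allylic hydroxyl is tolerated.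

Step 2
Reactants: 3 2-methylidene-4-(trimethylsilyl)but-3-yn-1-ol
Product: 4 2-methylidenebut-3-yn-1-ol
Conditions: K2CO3 (0.2 equiv), MeOH, 0 °C to rt; careful concentration, product kept as a solution
Reagents that add atoms: none
Why: Base-catalysed methanolysis of the alkynyl C–Si bond (protodesilylation) should free the terminal alkyne without touching the allylic alcohol or the 1,1-disubstituted alkene.

Step 3
Reactants: 4 2-methylidenebut-3-yn-1-ol
Product: 7 (Z)-2-methylidene-4-(4,4,5,5-tetramethyl-1,3,2-dioxaborolan-2-yl)but-3-en-1-ol, via O-boryl enyne 5 (not isolated), via O-boryl dienylboronate 6 (not isolated)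
Conditions: HBpin (1.0 equiv), Et3N, cyclohexane, rt to 40 °C until H2 evolution stops; then [Rh(cod)Cl]2 (1.5 mol%), P(iPr)3 (6 mol%), HBpin (0.9 equiv), rt; aq NH4Cl work-up
Reagents that add atoms: pinacolborane, [H]B1OC(C)(C)C(C)(C)O1
Why: After the hydroxyl is masked in the flask as its pinacol borate by dehydrogenative O-borylation, rhodium-catalysed Z-selective (formal trans) hydroboration of the terminal alkyne through a rhodium vinylidene should place boron on the terminal carbon cis to C3, and aqueous work-up cleaves the O–B bond again.

Step 4
Reactants: 7 (Z)-2-methylidene-4-(4,4,5,5-tetramethyl-1,3,2-dioxaborolan-2-yl)but-3-en-1-ol; 8 3-bromo-4-fluorobenzaldehyde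
Product: 10 3-methylidene-2,3-dihydro-1-benzoxepine-7-carbaldehyde, via fluoroaryl dienol 9 (not isolated)
Conditions: Pd(dppf)Cl2 (5 mol%), Cs2CO3 (3 equiv), H2O (5 equiv), degassed DMSO (0.03 M), 60 °C, then 95 °C
Reagents that add atoms: none
Why: Zerovalent palladium inserts into the C–Br bond of 8 (the C–F bond is inert to it), the base-activated (Z)-alkenylboronate 7 transmetalates, and reductive elimination forms the aryl–C5 bond with retention of the Z geometry to give 9; its cesium alkoxide then attacks the fluorine-bearing carbon para to the formyl group (Meisenheimer adduct, loss of fluoride) and forms the aryl–O1 bond. The closest known reaction type is the one-pot Suzuki–Miyaura coupling/intramolecular SNAr annulation of ortho-halofluoroarenes with hydroxyl-bearing boron partners, as used for dibenzofurans and related oxygen heterocycles. The seven-membered oxepine ring is the only ring closed, by intramolecular addition–elimination at C9a through the tether O1–C2–C3–C4=C5, which the Z alkene holds next to the C–F bond. No stereocentre is created; the cis C4=C5 alkene comes from 7 and is locked by the ring. The step needs site selectivity (C–C at C5a, C–O at C9a) and sequence control (coupling before ether formation, since an aryl ether formed first could close by a Heck-type carbopalladation of the 1,1-disubstituted alkene): the bromine/fluorine pair and the para-formyl group secure the first, and running the coupling at 60 °C before heating to 95 °C at high dilution secures the second.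

Step 5
Reactants: 10 3-methylidene-2,3-dihydro-1-benzoxepine-7-carbaldehyde
Product: 11 (3-methylidene-2,3-dihydro-1-benzoxepin-7-yl)methanol
Conditions: NaBH4, MeOH/THF, 0 °C; aqueous quench
Reagents that add atoms: none
Why: Chemoselective 1,2-reduction of the aryl aldehyde by borohydride should leave the unpolarised styrenyl diene and the allyl aryl ether untouched.

Step 6
Reactants: 11 (3-methylidene-2,3-dihydro-1-benzoxepin-7-yl)methanol; 12 octadecanoyl chloride
Product: 13 (3-methylidene-2,3-dihydro-1-benzoxepin-7-yl)methyl octadecanoate
Conditions: Et3N, DMAP (cat.), CH2Cl2, 0 °C to rt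
Reagents that add atoms: none
Why: DMAP-catalysed acylation (nucleophilic acyl substitution) of the primary benzylic alcohol under amine-buffered conditions should give the ester while avoiding acid-mediated isomerisation of the exocyclic diene.

Compound list
1 | 2-bromoprop-2-en-1-ol | C=C(Br)CO | starting material
2 | ethynyltrimethylsilane | C#C[Si](C)(C)C | starting material
3 | 2-methylidene-4-(trimethylsilyl)but-3-yn-1-ol | C=C(CO)C#C[Si](C)(C)C | intermediate
4 | 2-methylidenebut-3-yn-1-ol | C=C(CO)C#C | intermediate
5 | 4,4,5,5-tetramethyl-2-[(2-methylidenebut-3-yn-1-yl)oxy]-1,3,2-dioxaborolane (O-boryl enyne) | C=C(COB1OC(C)(C)C(C)(C)O1)C#C | intermediate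
6 | (Z)-4,4,5,5-tetramethyl-2-{[2-methylidene-4-(4,4,5,5-tetramethyl-1,3,2-dioxaborolan-2-yl)but-3-en-1-yl]oxy}-1,3,2-dioxaborolane (O-boryl dienylboronate) | C=C(COB1OC(C)(C)C(C)(C)O1)/C=C\B1OC(C)(C)C(C)(C)O1 | intermediate
7 | (Z)-2-methylidene-4-(4,4,5,5-tetramethyl-1,3,2-dioxaborolan-2-yl)but-3-en-1-ol | C=C(CO)/C=C\B1OC(C)(C)C(C)(C)O1 | intermediate
8 | 3-bromo-4-fluorobenzaldehyde | O=Cc1ccc(F)c(Br)c1 | starting material
9 | (Z)-4-fluoro-3-(4-hydroxy-3-methylidenebut-1-en-1-yl)benzaldehyde (fluoroaryl dienol) | C=C(CO)/C=C\c1cc(C=O)ccc1F | intermediate
10 | 3-methylidene-2,3-dihydro-1-benzoxepine-7-carbaldehyde | C=C1C=Cc2cc(C=O)ccc2OC1 | intermediate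
11 | (3-methylidene-2,3-dihydro-1-benzoxepin-7-yl)methanol | C=C1C=Cc2cc(CO)ccc2OC1 | intermediate
12 | octadecanoyl chloride (stearoyl chloride) | CCCCCCCCCCCCCCCCCC(=O)Cl | starting material
13 | (3-methylidene-2,3-dihydro-1-benzoxepin-7-yl)methyl octadecanoate | C=C1C=Cc2cc(COC(=O)CCCCCCCCCCCCCCCCC)ccc2OC1 | target

Total step count: 6
Longest linear sequence: 6 (1 to 3 to 4 to 7 to 10 to 11 to 13; 2, 8 and 12 enter as commercial partners)

Steps most likely to fail

Step 4. The dienylboronate may protodeboronate or isomerise from Z to E before transmetalation. Ether formation may run ahead of the coupling and divert into a Heck-type closure. The ring closure may be slow with carbonate alone. Zerovalent palladium may ionise the allyl aryl ether of the product. The fallback sets out from 7 and 12 and comes back to the route at 13. It makes the aryl–O1 bond by palladium-catalysed etherification instead of SNAr and carries the ester from the start. Commercial (4-bromo-3-iodophenyl)methanol is acylated with 12 (Et3N, DMAP, CH2Cl2) to give 4-bromo-3-iodobenzyl octadecanoate F1. F1 and 7 are then heated with Pd(OAc)2, 2-(di-tert-butylphosphino)-1,1'-binaphthyl and Cs2CO3 in toluene (50 °C, then 80 °C). Suzuki–Miyaura coupling at the C–I bond should give (Z)-4-bromo-3-(4-hydroxy-3-methylidenebut-1-en-1-yl)benzyl octadecanoate F2, which is not isolated. Intramolecular C–O coupling at the C–Br bond should then close the oxepine ring and give 13 directly, which makes steps 5 and 6 unnecessary.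

Step 3. The free hydroxyl may be borylated incompletely, the Z-boronate may isomerise to E once the alkyne is consumed, or the hydride may add across the conjugated enyne in a 1,4 sense. The fallback sets out from 1 and comes back to the route at 7; the Z geometry is bought in a preformed two-carbon unit instead of being set by hydroboration. (Z)-1,2-Bis(4,4,5,5-tetramethyl-1,3,2-dioxaborolan-2-yl)ethene F3 is made by syn-diboration of acetylene with bis(pinacolato)diboron and Pt(PPh3)4 in DMF at 80 °C. Used in excess, F3 is coupled once with 1 (Pd(PPh3)4, K3PO4, dioxane/H2O, 50 °C) with retention of alkene geometry, which should give 7 and bypass steps 1 to 3.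

Step 2. The small terminal enynol may be lost on concentration or may oligomerise under base. The fallback sets out from 3 and comes back to the route at 7, so the volatile compound 4 is never handled. Iododesilylation of 3 with N-iodosuccinimide and catalytic AgNO3 in DMF should give 4-iodo-2-methylidenebut-3-yn-1-ol F4. Cis-reduction of the iodoalkyne with diimide (from 2-nitrobenzenesulfonyl hydrazide and Et3N, THF/iPrOH, rt) should give (Z)-4-iodo-2-methylidenebut-3-en-1-ol F5. Miyaura borylation with bis(pinacolato)diboron (Pd(PPh3)2Cl2, PPh3, KOPh, toluene, 50 °C) with retention of geometry then returns to 7.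

Further compounds
F1 | step 4 | 4-bromo-3-iodobenzyl octadecanoate | CCCCCCCCCCCCCCCCCC(=O)OCc1ccc(Br)c(I)c1
F2 | step 4 | (Z)-4-bromo-3-(4-hydroxy-3-methylidenebut-1-en-1-yl)benzyl octadecanoate | C=C(CO)/C=C\c1cc(COC(=O)CCCCCCCCCCCCCCCCC)ccc1Br
F3 | step 3 | (Z)-1,2-bis(4,4,5,5-tetramethyl-1,3,2-dioxaborolan-2-yl)ethene | CC1(C)OB(/C=C\B2OC(C)(C)C(C)(C)O2)OC1(C)C
F4 | step 2 | 4-iodo-2-methylidenebut-3-yn-1-ol | C=C(CO)C#CI
F5 | step 2 | (Z)-4-iodo-2-methylidenebut-3-en-1-ol | C=C(CO)/C=C\I
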